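The cyclohexane (ring locants: C1 bears the chain, C2 is CMe2, C3 is CHOH, C6 is C(Me)OH) is disconnected at C3–C4. The key step exploits the 1,4-relationship of the ring oxygens on C3 and C6: they are tied as a γ-lactone (C3 the acyl carbon, its ring oxygen on C6) whose C6 carries a 2-iodoethyl arm (C5–C4). SmI2 makes C4 a carbon nucleophile that attacks the lactone carbonyl; collapse of the bridged hemiketal closes the carbocycle and frees the C6 hydroxyl and a C3 ketone in one operation. C1 comes from an iridium-catalysed allylation, C6 from a Felkin–Anh methyl addition, C3 from L-Selectride, the chain carbinol from (R)-linalool.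

Key step: step 10

Assumption: the (Ra,R,R) antipode of the phosphoramidite ligand is taken to give the (3S) ester 8 from the (E)-carbonate 6; if the sense of induction is the opposite, the (Sa,S,S) ligand is used with no other change.

Step 1
Reactants: 1 (R)-(−)-linalool
Product: 3 (3R)-3,7-dimethyloct-6-ene-1,3-diol, via B-alkyl-9-BBN adduct 2 (not isolated)
Conditions: 9-BBN (1.3 equiv), THF, 0 → 23 °C; then NaOH (aq), H2O2, 0 °C
Reagents that add atoms: hydrogen peroxide, OO
Why: Anti-Markovnikov hydroboration–oxidation, in which 9-BBN adds only to the monosubstituted vinyl group (the trisubstituted alkene is too hindered) and the existing carbinol centre is not touched.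

Step 2
Reactants: 3 (3R)-3,7-dimethyloct-6-ene-1,3-diol
Product: 4 (4R)-2,2,4-trimethyl-4-(4-methylpent-3-en-1-yl)-1,3-dioxane
Conditions: 2,2-dimethoxypropane, PPTS (cat.), CH2Cl2, 23 °C
Reagents that add atoms: 2,2-dimethoxypropane, COC(C)(C)OC
Why: Acid-catalysed ketal exchange gives the six-membered isopropylidene ketal, which masks both chain hydroxyls against the organometallic, reducing and oxidising steps that follow.

Step 3
Reactants: 4 (4R)-2,2,4-trimethyl-4-(4-methylpent-3-en-1-yl)-1,3-dioxane; 5 allyl methyl carbonate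
Product: 6 methyl (2E)-5-[(4R)-2,2,4-trimethyl-1,3-dioxan-4-yl]pent-2-en-1-yl carbonate
Conditions: second-generation Hoveyda–Grubbs catalyst RuCl2(H2IMes)(=CH–C6H4-2-OiPr) (5 mol %), 5 (4 equiv), CH2Cl2, 40 °C
Reagents that add atoms: none
Why: Olefin cross-metathesis exchanges the 2-methylprop-1-enyl terminus for the allyl carbonate unit with loss of volatile isobutene, and the disubstituted product should form mainly as the E isomer.

Step 4
Reactants: 6 methyl (2E)-5-[(4R)-2,2,4-trimethyl-1,3-dioxan-4-yl]pent-2-en-1-yl carbonate; 7 1-methoxy-2-methyl-1-(trimethylsilyloxy)prop-1-ene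
Product: 8 methyl (3S)-2,2-dimethyl-3-{2-[(4R)-2,2,4-trimethyl-1,3-dioxan-4-yl]ethyl}pent-4-enoate
Conditions: [Ir(cod)Cl]2 (2 mol %), (Ra,R,R)-O,O′-(1,1′-binaphthyl-2,2′-diyl) N,N-bis(1-phenylethyl)phosphoramidite (4 mol %, pre-activated with n-PrNH2), 7 (1.5 equiv), CsF (10 mol %), THF, 50 °C
Reagents that add atoms: none
Why: Iridium-catalysed asymmetric allylic alkylation with a silyl ketene acetal is branched-selective, so the enolate carbon attacks the substituted allyl terminus and the ring C1 stereocentre is set under ligand control next to the new quaternary C2.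

Step 5
Reactants: 8 methyl (3S)-2,2-dimethyl-3-{2-[(4R)-2,2,4-trimethyl-1,3-dioxan-4-yl]ethyl}pent-4-enoate
Product: 10 methyl (3R)-3-formyl-2,2-dimethyl-5-[(4R)-2,2,4-trimethyl-1,3-dioxan-4-yl]pentanoate, via secondary ozonide 9 (not isolated)
Conditions: O3, CH2Cl2, −78 °C; then PPh3, −78 → 23 °C
Reagents that add atoms: ozone, [O-][O+]=O
Why: Ozonolysis with reductive work-up cleaves the only C=C bond to the α-branched aldehyde under neutral conditions that should not epimerise ring C1.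

Step 6
Reactants: 10 methyl (3R)-3-formyl-2,2-dimethyl-5-[(4R)-2,2,4-trimethyl-1,3-dioxan-4-yl]pentanoate
Product: 11 methyl (3R)-3-(1-hydroxyprop-2-en-1-yl)-2,2-dimethyl-5-[(4R)-2,2,4-trimethyl-1,3-dioxan-4-yl]pentanoate (both carbinol epimers)
Conditions: CH2=CHMgBr (1.2 equiv), THF, −78 °C; AcOH in THF at −78 °C
Reagents that add atoms: vinylmagnesium bromide, C=C[Mg]Br
Why: Grignard 1,2-addition to the aldehyde is run and quenched cold so that the hydroxy ester does not lactonise, and the new carbinol centre needs no control because it is oxidised in the next step.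

Step 7
Reactants: 11 methyl (3R)-3-(1-hydroxyprop-2-en-1-yl)-2,2-dimethyl-5-[(4R)-2,2,4-trimethyl-1,3-dioxan-4-yl]pentanoate
Product: 12 methyl (3R)-2,2-dimethyl-3-(prop-2-enoyl)-5-[(4R)-2,2,4-trimethyl-1,3-dioxan-4-yl]pentanoate
Conditions: Dess–Martin periodinane, NaHCO3, CH2Cl2, 0 → 23 °C
Reagents that add atoms: none
Why: Dess–Martin oxidation of the allylic alcohol gives the vinyl ketone under buffered, non-basic conditions that spare the α-stereocentre and the ketal.

Step 8
Reactants: 12 methyl (3R)-2,2-dimethyl-3-(prop-2-enoyl)-5-[(4R)-2,2,4-trimethyl-1,3-dioxan-4-yl]pentanoate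
Product: 14 (4R,5S)-5-ethenyl-3,3,5-trimethyl-4-{2-[(4R)-2,2,4-trimethyl-1,3-dioxan-4-yl]ethyl}oxolan-2-one, via lithium alkoxide 13 (not isolated)
Conditions: MeLi (1.15 equiv), Et2O/THF, −78 °C; then warm to 23 °C
Reagents that add atoms: methyllithium, [Li]C
Why: 1,2-Addition of methyllithium to the enone under Felkin–Anh control (the CMe2CO2Me group lies anti to the incoming methyl, which passes the α-hydrogen) sets the ring C6 carbinol, and on warming the alkoxide closes the γ-lactone by intramolecular transesterification.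

Step 9
Reactants: 14 (4R,5S)-5-ethenyl-3,3,5-trimethyl-4-{2-[(4R)-2,2,4-trimethyl-1,3-dioxan-4-yl]ethyl}oxolan-2-one
Product: 16 (4R,5S)-5-(2-iodoethyl)-3,3,5-trimethyl-4-{2-[(4R)-2,2,4-trimethyl-1,3-dioxan-4-yl]ethyl}oxolan-2-one, via alkylzirconocene chloride 15 (not isolated)
Conditions: Cp2Zr(H)Cl (1.5 equiv), THF, 23 °C; then I2, 0 °C
Reagents that add atoms: iodine, II
Why: Hydrozirconation places zirconium on the terminal carbon of the vinyl group for steric reasons, and iodinolysis of the C–Zr bond gives the primary iodide while the hindered lactone is left intact.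

Step 10
Reactants: 16 (4R,5S)-5-(2-iodoethyl)-3,3,5-trimethyl-4-{2-[(4R)-2,2,4-trimethyl-1,3-dioxan-4-yl]ethyl}oxolan-2-one
Product: 19 (3R,4S)-4-hydroxy-2,2,4-trimethyl-3-{2-[(4R)-2,2,4-trimethyl-1,3-dioxan-4-yl]ethyl}cyclohexan-1-one, via alkylsamarium diiodide 17 (not isolated), via bridged hemiketal alkoxide 18 (not isolated)
Conditions: SmI2 (2.5 equiv), Fe(PhCOCHCOPh)3 (2 mol %), THF, −30 → 23 °C; aq. NH4Cl
Reagents that add atoms: none
Why: Two single-electron transfers from SmI2 convert the primary iodide into the alkylsamarium 17, whose carbon (ring C4) adds to the lactone carbonyl (ring C3) to give the 7-oxabicyclo[2.2.1]heptane hemiketal alkoxide 18, and cleavage of its C3–O bond then releases the strain and delivers the keto alkoxide. The closest known reaction type is the SmI2-promoted intramolecular nucleophilic acyl substitution (Barbier type) of iodoalkyl esters and lactones. The six-membered carbocycle closes in a 6-exo-trig mode. No new stereocentre is formed: C1 and C6 are not enolisable in 19 and are carried over unchanged, and C3 is set afterwards by reduction. The step needs attack at the acyl carbon in preference to simple C–I reduction, 1,3-elimination and further reduction of the product ketone; the short tether held over the lactone face by the fully substituted C6 and C2, and the low reducing power of SmI2 towards dialkyl ketones without strong donor additives, should secure this.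

Step 11
Reactants: 19 (3R,4S)-4-hydroxy-2,2,4-trimethyl-3-{2-[(4R)-2,2,4-trimethyl-1,3-dioxan-4-yl]ethyl}cyclohexan-1-one
Product: 20 (1S,2R,4S)-1,3,3-trimethyl-2-{2-[(4R)-2,2,4-trimethyl-1,3-dioxan-4-yl]ethyl}cyclohexane-1,4-diol
Conditions: L-Selectride, LiBH(s-Bu)3 (2.5 equiv), THF, −78 °C; then H2O
Reagents that add atoms: none
Why: Bulky-hydride reduction, in which L-Selectride attacks the ketone next to the gem-dimethyl carbon from the equatorial direction of the chair that holds the C1 chain equatorial, should give the axial C3 alcohol trans to the chain.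

Step 12
Reactants: 20 (1S,2R,4S)-1,3,3-trimethyl-2-{2-[(4R)-2,2,4-trimethyl-1,3-dioxan-4-yl]ethyl}cyclohexane-1,4-diol
Product: 21 (1S,2R,4S)-2-[(3R)-3,5-dihydroxy-3-methylpentyl]-1,3,3-trimethylcyclohexane-1,4-diol
Conditions: PPTS (0.2 equiv), MeOH, 40 °C
Reagents that add atoms: none
Why: Mild acid-catalysed transketalisation in methanol removes the isopropylidene group without ionising the tertiary alcohols.

Step 13
Reactants: 21 (1S,2R,4S)-2-[(3R)-3,5-dihydroxy-3-methylpentyl]-1,3,3-trimethylcyclohexane-1,4-diol; 22 umbelliferone (7-hydroxy-2H-chromen-2-one)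
Product: 23 7-{[(3R)-5-[(1R,3S,6S)-3,6-dihydroxy-2,2,6-trimethylcyclohexyl]-3-hydroxy-3-methylpentyl]oxy}-2H-chromen-2-one (CNP0210598.2)
Conditions: PPh3, DIAD, THF, 0 → 23 °C
Reagents that add atoms: none
Why: Mitsunobu etherification, in which only the primary alcohol forms a reactive alkoxyphosphonium ion that the acidic phenol displaces, while the tertiary alcohols and the hindered axial secondary alcohol next to the quaternary carbon stay free.

Compound list
1 | (R)-(−)-linalool, (3R)-3,7-dimethylocta-1,6-dien-3-ol | CC(C)=CCC[C@@](C)(O)C=C | starting material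
2 | 9-[(3S)-3-hydroxy-3,7-dimethyloct-6-en-1-yl]-9-borabicyclo[3.3.1]nonane (not isolated) | CC(C)=CCC[C@@](C)(O)CCB1C2CCCC1CCC2 | intermediate
3 | (3R)-3,7-dimethyloct-6-ene-1,3-diol | CC(C)=CCC[C@@](C)(O)CCO | intermediate
4 | (4R)-2,2,4-trimethyl-4-(4-methylpent-3-en-1-yl)-1,3-dioxane | CC(C)=CCC[C@@]1(C)OC(C)(C)OCC1 | intermediate
5 | allyl methyl carbonate | C=CCOC(=O)OC | starting material
6 | methyl (2E)-5-[(4R)-2,2,4-trimethyl-1,3-dioxan-4-yl]pent-2-en-1-yl carbonate | COC(=O)OC/C=C/CC[C@@]1(C)OC(C)(C)OCC1 | intermediate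
7 | 1-methoxy-2-methyl-1-(trimethylsilyloxy)prop-1-ene | COC(O[Si](C)(C)C)=C(C)C | starting material
8 | methyl (3S)-2,2-dimethyl-3-{2-[(4R)-2,2,4-trimethyl-1,3-dioxan-4-yl]ethyl}pent-4-enoate | COC(=O)C(C)(C)[C@@H](CC[C@@]1(C)OC(C)(C)OCC1)C=C | intermediate
9 | methyl (3R)-2,2-dimethyl-3-(1,2,4-trioxolan-3-yl)-5-[(4R)-2,2,4-trimethyl-1,3-dioxan-4-yl]pentanoate, secondary ozonide (not isolated) | COC(=O)C(C)(C)[C@@H](CC[C@@]1(C)OC(C)(C)OCC1)C1OCOO1 | intermediate
10 | methyl (3R)-3-formyl-2,2-dimethyl-5-[(4R)-2,2,4-trimethyl-1,3-dioxan-4-yl]pentanoate | COC(=O)C(C)(C)[C@@H](CC[C@@]1(C)OC(C)(C)OCC1)C=O | intermediate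
11 | methyl (3R)-3-(1-hydroxyprop-2-en-1-yl)-2,2-dimethyl-5-[(4R)-2,2,4-trimethyl-1,3-dioxan-4-yl]pentanoate, both carbinol epimers | COC(=O)C(C)(C)[C@@H](CC[C@@]1(C)OC(C)(C)OCC1)C(O)C=C | intermediate
12 | methyl (3R)-2,2-dimethyl-3-(prop-2-enoyl)-5-[(4R)-2,2,4-trimethyl-1,3-dioxan-4-yl]pentanoate | COC(=O)C(C)(C)[C@@H](CC[C@@]1(C)OC(C)(C)OCC1)C(=O)C=C | intermediate
13 | methyl (3R)-3-[(2S)-2-(lithiooxy)but-3-en-2-yl]-2,2-dimethyl-5-[(4R)-2,2,4-trimethyl-1,3-dioxan-4-yl]pentanoate (not isolated) | COC(=O)C(C)(C)[C@@H](CC[C@@]1(C)OC(C)(C)OCC1)[C@@](C)(O[Li])C=C | intermediate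
14 | (4R,5S)-5-ethenyl-3,3,5-trimethyl-4-{2-[(4R)-2,2,4-trimethyl-1,3-dioxan-4-yl]ethyl}oxolan-2-one | CC1(C)[C@@H](CC[C@@]2(C)OC(C)(C)OCC2)[C@@](C)(OC1=O)C=C | intermediate
15 | chlorobis(cyclopentadienyl){2-[(2S,3R)-2,4,4-trimethyl-5-oxo-3-{2-[(4R)-2,2,4-trimethyl-1,3-dioxan-4-yl]ethyl}oxolan-2-yl]ethyl}zirconium (not isolated) | CC1(C)[C@@H](CC[C@@]2(C)OC(C)(C)OCC2)[C@@](C)(OC1=O)CC[Zr](Cl)(C3C=CC=C3)C4C=CC=C4 | intermediate
16 | (4R,5S)-5-(2-iodoethyl)-3,3,5-trimethyl-4-{2-[(4R)-2,2,4-trimethyl-1,3-dioxan-4-yl]ethyl}oxolan-2-one | CC1(C)[C@@H](CC[C@@]2(C)OC(C)(C)OCC2)[C@@](C)(OC1=O)CCI | intermediate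
17 | diiodo{2-[(2S,3R)-2,4,4-trimethyl-5-oxo-3-{2-[(4R)-2,2,4-trimethyl-1,3-dioxan-4-yl]ethyl}oxolan-2-yl]ethyl}samarium (not isolated) | CC1(C)[C@@H](CC[C@@]2(C)OC(C)(C)OCC2)[C@@](C)(OC1=O)CC[Sm](I)I | intermediate
18 | diiodosamarium 2,2,4-trimethyl-3-{2-[(4R)-2,2,4-trimethyl-1,3-dioxan-4-yl]ethyl}-7-oxabicyclo[2.2.1]heptan-1-olate, configuration at C3 and C4 as in 16 (not isolated) | CC1(C)[C@@H](CC[C@@]3(C)OC(C)(C)OCC3)[C@@]2(C)O[C@]1(O[Sm](I)I)CC2 | intermediate
19 | (3R,4S)-4-hydroxy-2,2,4-trimethyl-3-{2-[(4R)-2,2,4-trimethyl-1,3-dioxan-4-yl]ethyl}cyclohexan-1-one | CC1(C)[C@@H](CC[C@@]2(C)OC(C)(C)OCC2)[C@@](C)(O)CCC1=O | intermediate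
20 | (1S,2R,4S)-1,3,3-trimethyl-2-{2-[(4R)-2,2,4-trimethyl-1,3-dioxan-4-yl]ethyl}cyclohexane-1,4-diol | CC1(C)[C@@H](CC[C@@]2(C)OC(C)(C)OCC2)[C@@](C)(O)CC[C@@H]1O | intermediate
21 | (1S,2R,4S)-2-[(3R)-3,5-dihydroxy-3-methylpentyl]-1,3,3-trimethylcyclohexane-1,4-diol | CC1(C)[C@@H](CC[C@@](C)(O)CCO)[C@@](C)(O)CC[C@@H]1O | intermediate
22 | umbelliferone, 7-hydroxy-2H-chromen-2-one | Oc1ccc2ccc(=O)oc2c1 | starting material
23 | 7-{[(3R)-5-[(1R,3S,6S)-3,6-dihydroxy-2,2,6-trimethylcyclohexyl]-3-hydroxy-3-methylpentyl]oxy}-2H-chromen-2-one (CNP0210598.2) | CC1(C)[C@@H](CC[C@@](C)(O)CCOc2ccc3ccc(=O)oc3c2)[C@@](C)(O)CC[C@@H]1O | target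

Total step count: 13. Longest linear sequence: 13 steps, from (R)-linalool 1 to 23.

Steps most likely to fail

Step 10. The alkylsamarium may be protonated (net reduction of C–I to C–H) before it reaches the hindered acyl carbon, or it may expel the carboxylate by 1,3-elimination. The fallback replaces the reductive organometallic by a stabilised carbanion. It sets out from 16: displacement of iodide with PhSO2Na (DMF, 60 °C) gives the phenyl sulfone F1. LDA (2.2 equiv, THF, −78 → 0 °C) forms the α-sulfonyl carbanion at ring C4, which acylates on the lactone carbonyl (Dieckmann-type closure of the same C3–C4 bond) to give the β-keto sulfone F2; deprotonation of the product drives the closure. Reductive desulfonylation (SmI2, THF/MeOH, −78 °C) returns to the route at 19.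

Step 8. Facial selectivity in the acyclic methyl addition may be poor, and lactonisation of the tertiary alkoxide may be incomplete. The fallback moves the methyl addition onto the ring, where the axial C2 methyl blocks one face. It sets out from 11: LiAlH4 (THF, 0 °C) gives the diol F3, and Dess–Martin periodinane oxidises both hydroxyls to the keto aldehyde F4. SmI2 (THF, t-BuOH, −78 °C) closes the C3–C4 bond by ketyl–olefin cyclisation of the aldehyde ketyl onto the vinyl ketone (6-endo), giving the hydroxy ketone F5 as a mixture at C3. MeLi/CeCl3 (THF, −78 °C) should add to the ring ketone from the equatorial side to give the diol F6. Dess–Martin oxidation of the secondary alcohol returns to the route at 19.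

Step 4. The hindered tetrasubstituted ketene acetal may give a low branched-to-linear ratio or low enantioselectivity on an aliphatic allyl carbonate. The fallback sets C1 by chirality transfer in a sigmatropic rearrangement. It sets out from 4: cross-metathesis (same ruthenium catalyst) with (R)-but-3-en-2-yl 2-methylpropanoate F7, made from commercial (R)-but-3-en-2-ol and isobutyryl chloride, gives the allylic ester F8. LDA and Me3SiCl (THF, −78 °C) give the silyl ketene acetal F9, which on warming to 60 °C undergoes Ireland–Claisen rearrangement through a chair transition state with the carbinol methyl equatorial, giving the silyl ester F10. Aqueous work-up gives the acid F11 and Me3SiCHN2 (MeOH/toluene) the methyl ester F12. Ozonolysis with PPh3 work-up returns to the route at 10.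

Further compounds
F1 | step 10 | (4R,5S)-5-[2-(benzenesulfonyl)ethyl]-3,3,5-trimethyl-4-{2-[(4R)-2,2,4-trimethyl-1,3-dioxan-4-yl]ethyl}oxolan-2-one | CC1(C)[C@@H](CC[C@@]2(C)OC(C)(C)OCC2)[C@@](C)(OC1=O)CCS(=O)(=O)c3ccccc3
F2 | step 10 | (3R,4S)-6-(benzenesulfonyl)-4-hydroxy-2,2,4-trimethyl-3-{2-[(4R)-2,2,4-trimethyl-1,3-dioxan-4-yl]ethyl}cyclohexan-1-one, both C6 epimers | CC1(C)[C@@H](CC[C@@]2(C)OC(C)(C)OCC2)[C@@](C)(O)CC(S(=O)(=O)c3ccccc3)C1=O
F3 | step 8 | (3R)-2,2-dimethyl-3-{2-[(4R)-2,2,4-trimethyl-1,3-dioxan-4-yl]ethyl}hex-5-ene-1,4-diol, both C4 epimers | OCC(C)(C)[C@@H](CC[C@@]1(C)OC(C)(C)OCC1)C(O)C=C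
F4 | step 8 | (3R)-2,2-dimethyl-4-oxo-3-{2-[(4R)-2,2,4-trimethyl-1,3-dioxan-4-yl]ethyl}hex-5-enal | O=CC(C)(C)[C@@H](CC[C@@]1(C)OC(C)(C)OCC1)C(=O)C=C
F5 | step 8 | (2R)-4-hydroxy-3,3-dimethyl-2-{2-[(4R)-2,2,4-trimethyl-1,3-dioxan-4-yl]ethyl}cyclohexan-1-one, both C4 epimers | CC1(C)[C@@H](CC[C@@]2(C)OC(C)(C)OCC2)C(=O)CCC1O
F6 | step 8 | (1S,2R)-1,3,3-trimethyl-2-{2-[(4R)-2,2,4-trimethyl-1,3-dioxan-4-yl]ethyl}cyclohexane-1,4-diol, both C4 epimers | CC1(C)[C@@H](CC[C@@]2(C)OC(C)(C)OCC2)[C@@](C)(O)CCC1O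
F7 | step 4 | (2R)-but-3-en-2-yl 2-methylpropanoate | CC(C)C(=O)O[C@H](C)C=C
F8 | step 4 | (2R,3E)-6-[(4R)-2,2,4-trimethyl-1,3-dioxan-4-yl]hex-3-en-2-yl 2-methylpropanoate | CC(C)C(=O)O[C@H](C)/C=C/CC[C@@]1(C)OC(C)(C)OCC1
F9 | step 4 | trimethyl[(2-methyl-1-{[(2R,3E)-6-[(4R)-2,2,4-trimethyl-1,3-dioxan-4-yl]hex-3-en-2-yl]oxy}prop-1-en-1-yl)oxy]silane | CC(C)=C(O[Si](C)(C)C)O[C@H](C)/C=C/CC[C@@]1(C)OC(C)(C)OCC1
F10 | step 4 | trimethylsilyl (3S,4E)-2,2-dimethyl-3-{2-[(4R)-2,2,4-trimethyl-1,3-dioxan-4-yl]ethyl}hex-4-enoate | C[Si](C)(C)OC(=O)C(C)(C)[C@@H](CC[C@@]1(C)OC(C)(C)OCC1)/C=C/C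
F11 | step 4 | (3S,4E)-2,2-dimethyl-3-{2-[(4R)-2,2,4-trimethyl-1,3-dioxan-4-yl]ethyl}hex-4-enoic acid | OC(=O)C(C)(C)[C@@H](CC[C@@]1(C)OC(C)(C)OCC1)/C=C/C
F12 | step 4 | methyl (3S,4E)-2,2-dimethyl-3-{2-[(4R)-2,2,4-trimethyl-1,3-dioxan-4-yl]ethyl}hex-4-enoate | COC(=O)C(C)(C)[C@@H](CC[C@@]1(C)OC(C)(C)OCC1)/C=C/C
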